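- Start from a balance: substrate leaves by itself to become intermediate, and intermediate leaves by taking up one partner. So intermediate equals substrate spent minus partner spent, in percent of the substrate charged, whatever target later becomes.

all flasks: substrate 0.10 M

| charge | partner | remark | time |
|---|---|---|---|
| blue | 0.048 M | run made earlier |  |
| grey | 0.064 M | run made earlier |  |
| green | 0.10 M | run made earlier |  |
| dusk | 0.0500 M |  | 12 min |
| dawn | 0.0900 M |  | 6.0 min |

| run | time / min | intermediate / % | target / % | substrate / % |
|---|---|---|---|---|
| blue | 1.33 | 32.2 | 8.9 | 57.4 |
| blue | 2.50 | 41.3 | 16.5 | 34.1 |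
| blue | 4.00 | 45.8 | 17.3 | 17.7 |
| blue | 5.00 | 47.5 | 15.6 | 11.1 |
| blue | 6.00 | 48.6 | 13.5 | 7.7 |
| grey | 0.500 | 17.6 | 2.8 | 81.6 |
| grey | 1.50 | 31.1 | 12.9 | 53.1 |
| grey | 3.00 | 37.0 | 22.1 | 27.5 |
| grey | 4.00 | 36.6 | 21.5 | 17.5 |
| grey | 6.00 | 38.3 | 16.8 | 7.1 |
| green | 0.500 | 15.4 | 3.9 | 80.3 |
| green | 1.50 | 24.7 | 17.7 | 53.2 |
| green | 3.00 | 23.8 | 28.0 | 26.6 |
| green | 4.00 | 23.9 | 27.8 | 18.4 |
| green | 6.00 | 19.1 | 23.4 | 7.7 |

(standard deviation of a reading: 0.5 percentage points)

- the analysis behind the earlier runs scatters by 0.5 percentage points, standard deviation

* which of the two ends with the higher amount of intermediate, in percent of the substrate charged ("neither" if they lie within 2 percentage points) (dusk / dawn / neither)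
* intermediate at the end, in percent of the substrate charged, dusk
* intermediate at the end, in percent of the substrate charged, dawn

- That balance is a guess, so test it. Substrate reads 7.7 %, 7.1 % and 7.7 % at 6.00 min across the partner charges, which suits a step without partner, and blue gives it a decay constant of 0.430 min⁻¹.
- Your objection: the balance might overspend partner. It doesn't: at 6.00 min it leaves 4.30 % in blue and 26.8 % in green, in the same percent. That remainder fades at 0.492 min⁻¹ in blue, with intermediate near 47.5 %, and more slowly at 0.211 min⁻¹ in green, near 23.9 %.
- First answer for dusk: 50.0 % is its end level, the balance with substrate and partner both taken to zero, that is substrate charge minus partner charge as percent of the substrate charged. In dusk partner is the limiting reagent.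
- Objection: substrate is still there in dusk at 12 min, about 0.573 %, which lowers the answer.
- Round again: partner also remains in dusk. Take blue's remainder and let it fade at blue's rate up to 12 min, which leaves 0.225 % and raises the answer. I commit to 49.7 % for dusk.
- Dawn's end level, 10.0 %, is no answer, since partner remains at 6.0 min. Grey leaves 9.40 %, and a straight line from grey to green gives 22.0 %.
- Objection: with blue included, the remainder bends upward with charge, so that line runs high. The curve through the three runs gives 21.1 %. With 7.57 % of substrate left, I commit to 23.6 % for dawn, so dusk ends higher.
- The forecast names dusk, with 49.6 % for dusk and 24.8 % for dawn, the latter above my figure: “Intermediate therefore stalls once partner runs out”.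

The flask gives dusk, with 49.7 % in dusk and 23.1 % in dawn.

    substrate → intermediate (k = 0.00720 s⁻¹)
    partner + intermediate → target (k = 0.170 L mol⁻¹ s⁻¹)
    target → over-reaction product (k = 0.00650 s⁻¹)

- Dusk stands at its end level of 50.0 % within 0.30 percentage points: there the half-life of intermediate against partner grows from 1.9 min at 1.59 min to 4.6 h at 12.0 min, longer than the time allowed, with 0.496 % of its partner left. In dawn that half-life, taken at the charges, is 0.76 min, shorter than the 6.0 min allowed, and 22.9 % of its partner stands at the end. A neighbour of dusk with 0.030 M of partner has an end level of 70.0 % and ends at 69.5 %.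

The data stem from a simulated flask on assumed constants; the scatter is artificial.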